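**Plan**

Ring A is the benzene ring of the chromene, ring B the pyran and ring C the 4-hydroxyphenyl ring (chromene numbering). On ring A, C5 (arylethyl) is meta to both oxygens (O1 at C8a, hydroxyl at C7) and closed to electrophilic substitution, yet the run C7–O, C6–CO2Me, C5–CH2 is exactly what a C5–C6 aryne polarised by the C7 oxygen delivers.
Retrosynthesis: remove the ring-C silyl ether; cut ring B at C4–C4a and O1–C2 (to 3-methylbut-2-enal); cut C8–CH2 (prenyl); cut C5–CH2 and C6–CO2 together to a 3-alkoxyaryne, an arylethyl Grignard reagent and CO2.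
Forward: ring A is bought as 5-fluororesorcinol and ring C as 4-(2-bromoethyl)phenol; the aryne coupling joins the two-carbon chain and the carboxyl carbon to ring A in one flask.
Esterification, acetal cleavage and C-prenylation at C8 follow; ring B then closes at the single free ring-A carbon (C4a), and fluoride frees the ring-C phenol last.
Stereochemistry: the target has no stereocentre; the C3=C4 alkene is cis because it lies in ring B.

Key step: step 4

Remark: before ring B exists the compounds are named as benzoates (benzoate C3, between the two oxygens, becomes chromene C8; benzoate C5 becomes C4a); 4-(2-bromoethyl)phenol is taken as purchased and is also accessible from tyrosol with aqueous HBr.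

**Route**

Step 1
Reactants: 1 5-fluororesorcinol
Product: 2 1-fluoro-3,5-bis(methoxymethoxy)benzene
Conditions: NaH (2.4 equiv), DMF, 0 °C; MOMCl (2.4 equiv), 0 °C to rt
Reagents that add atoms: chloromethyl methyl ether (MOMCl), COCCl
Why: Williamson-type O-alkylation of both sodium phenoxides with the reactive α-chloro ether should give the bis-acetal, the C–F bond being inert under these conditions.

Step 2
Reactants: 3 4-(2-bromoethyl)phenol
Product: 4 [4-(2-bromoethyl)phenoxy]triisopropylsilane
Conditions: TIPSCl, imidazole, CH2Cl2, 0 °C to rt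
Reagents that add atoms: chlorotriisopropylsilane (TIPSCl), CC(C)[Si](Cl)(C(C)C)C(C)C
Why: Imidazole-promoted silylation of the phenol (silyl ether formation) should proceed without touching the primary bromide, and the bulky aryl silyl ether is chosen to survive organomagnesium chemistry, mild base and the later acidic acetal cleavage.

Step 3
Reactants: 4 [4-(2-bromoethyl)phenoxy]triisopropylsilane
Product: 5 {2-[4-(triisopropylsilyloxy)phenyl]ethyl}magnesium bromide (titrated THF solution, used directly)
Conditions: Mg turnings (activated with a little 1,2-dibromoethane), THF, 40 °C; titration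
Reagents that add atoms: magnesium, [Mg]
Why: Oxidative insertion of magnesium into the primary C–Br bond (Grignard reagent formation) is routine for 2-arylethyl bromides, and slow addition of 4 should keep Wurtz coupling low.

Step 4
Reactants: 2 1-fluoro-3,5-bis(methoxymethoxy)benzene; 5 {2-[4-(triisopropylsilyloxy)phenyl]ethyl}magnesium bromide; 6 carbon dioxide
Product: 10 2,4-bis(methoxymethoxy)-6-{2-[4-(triisopropylsilyloxy)phenyl]ethyl}benzoic acid, via 2-fluoro-4,6-bis(methoxymethoxy)phenyllithium 7 (not isolated), via 3,5-bis(methoxymethoxy)benzyne 8 (not isolated), via arylmagnesium bromide 9 (not isolated)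
Conditions: n-BuLi (1.0 equiv), THF, −78 °C, 45 min; 5 (2.0 equiv), −78 °C to rt; CO2 gas (6), 0 °C; cold 1 M HCl to pH 3
Reagents that add atoms: none
Why: At −78 °C n-BuLi should remove the ring proton flanked by fluorine and an acetal oxygen, the most acidic C–H of 2, to give aryllithium 7, which loses LiF on warming to form aryne 8. The acetal oxygen beside the triple bond polarises and distorts 8, so Grignard reagent 5 should add at the remote aryne carbon (new aryl–CH2 bond) and leave the carbanion on the carbon next to oxygen, where induction and chelation by the acetal stabilise arylmagnesium 9. Carbon dioxide then carboxylates 9 (new aryl–CO2H bond), so the two adjacent carbon substituents are installed in one flask with no alkene to reduce afterwards. The closest known reaction type is the three-component coupling of a 3-alkoxyaryne, generated from a fluoroarene, with a Grignard reagent and an electrophile. No ring closes and no stereocentre forms. The selectivity needed is regiochemical: in the deprotonation it rests on the acidifying fluorine at low temperature and on using no excess n-BuLi, and in the aryne addition on the methoxymethoxy group adjacent to the triple bond.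

Step 5
Reactants: 10 2,4-bis(methoxymethoxy)-6-{2-[4-(triisopropylsilyloxy)phenyl]ethyl}benzoic acid
Product: 11 methyl 2,4-bis(methoxymethoxy)-6-{2-[4-(triisopropylsilyloxy)phenyl]ethyl}benzoate
Conditions: MeI, KHCO3, DMF, rt
Reagents that add atoms: iodomethane, CI
Why: SN2 O-alkylation of the potassium carboxylate takes place at the methyl carbon of MeI and is therefore indifferent to the two ortho substituents that would block a Fischer esterification, while bicarbonate is too weak to disturb the aryl silyl ether.

Step 6
Reactants: 11 methyl 2,4-bis(methoxymethoxy)-6-{2-[4-(triisopropylsilyloxy)phenyl]ethyl}benzoate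
Product: 12 methyl 2,4-dihydroxy-6-{2-[4-(triisopropylsilyloxy)phenyl]ethyl}benzoate
Conditions: conc. HCl (cat.), MeOH, 45 °C
Reagents that add atoms: none
Why: Acid-catalysed transacetalisation to methanol should cleave both aryl methoxymethyl ethers, while the methyl ester is degenerate in methanol and the hindered triisopropylsilyl aryl ether resists dilute acid.

Step 7
Reactants: 12 methyl 2,4-dihydroxy-6-{2-[4-(triisopropylsilyloxy)phenyl]ethyl}benzoate; 13 prenyl bromide (1-bromo-3-methylbut-2-ene)
Product: 14 methyl 2,4-dihydroxy-3-(3-methylbut-2-en-1-yl)-6-{2-[4-(triisopropylsilyloxy)phenyl]ethyl}benzoate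
Conditions: NaH (1.1 equiv), toluene, 0 °C; 13 (1.1 equiv), rt to 50 °C
Reagents that add atoms: none
Why: Ortho C-alkylation of a sodium phenoxide as a tight ion pair in a non-polar solvent (C-prenylation) should favour C3, which is activated by both flanking oxygens and less hindered than C5 beside the arylethyl chain.

Step 8
Reactants: 14 methyl 2,4-dihydroxy-3-(3-methylbut-2-en-1-yl)-6-{2-[4-(triisopropylsilyloxy)phenyl]ethyl}benzoate; 15 3-methylbut-2-enal
Product: 17 methyl 7-hydroxy-2,2-dimethyl-8-(3-methylbut-2-en-1-yl)-5-{2-[4-(triisopropylsilyloxy)phenyl]ethyl}-2H-chromene-6-carboxylate, via ortho-quinone methide 16 (not isolated)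
Conditions: 15 (3 equiv), ethylenediammonium diacetate (20 mol %), toluene, reflux, 4 Å molecular sieves
Reagents that add atoms: none
Why: Ammonium-salt-catalysed Knoevenagel-type condensation of the enal at C5 (the only free ring carbon, ortho to the non-chelated 4-hydroxyl and para to the 2-hydroxyl) followed by dehydration should give ortho-quinone methide 16, whose oxa-6π electrocyclisation closes ring B, and only one chromene can form because C3 is blocked by the prenyl group.

Step 9
Reactants: 17 methyl 7-hydroxy-2,2-dimethyl-8-(3-methylbut-2-en-1-yl)-5-{2-[4-(triisopropylsilyloxy)phenyl]ethyl}-2H-chromene-6-carboxylate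
Product: 18 methyl 7-hydroxy-5-[2-(4-hydroxyphenyl)ethyl]-2,2-dimethyl-8-(3-methylbut-2-en-1-yl)-2H-chromene-6-carboxylate (CNP0133674.0)
Conditions: tetrabutylammonium fluoride (1.1 equiv), AcOH (1.1 equiv), THF, 0 °C
Reagents that add atoms: none
Why: Fluoride-induced cleavage of the aryl Si–O bond (desilylation), driven by Si–F bond formation and buffered by acetic acid, should release the ring-C phenol without affecting the ester, the chromene or the prenyl group.

**Compound list**

1 | 5-fluororesorcinol (5-fluorobenzene-1,3-diol) | Oc1cc(O)cc(F)c1 | starting material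
2 | 1-fluoro-3,5-bis(methoxymethoxy)benzene | COCOc1cc(F)cc(OCOC)c1 | intermediate
3 | 4-(2-bromoethyl)phenol | Oc1ccc(CCBr)cc1 | starting material
4 | [4-(2-bromoethyl)phenoxy]triisopropylsilane | CC(C)[Si](Oc1ccc(CCBr)cc1)(C(C)C)C(C)C | intermediate
5 | {2-[4-(triisopropylsilyloxy)phenyl]ethyl}magnesium bromide | Br[Mg]CCc1ccc(O[Si](C(C)C)(C(C)C)C(C)C)cc1 | intermediate
6 | carbon dioxide | O=C=O | starting material
7 | 2-fluoro-4,6-bis(methoxymethoxy)phenyllithium | [Li]c1c(F)cc(OCOC)cc1OCOC | intermediate
8 | 3,5-bis(methoxymethoxy)benzyne (1,2-didehydro-3,5-bis(methoxymethoxy)benzene) | COCOC1=CC(OCOC)=CC#C1 | intermediate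
9 | (2,4-bis(methoxymethoxy)-6-{2-[4-(triisopropylsilyloxy)phenyl]ethyl}phenyl)magnesium bromide | Br[Mg]c1c(OCOC)cc(OCOC)cc1CCc1ccc(O[Si](C(C)C)(C(C)C)C(C)C)cc1 | intermediate
10 | 2,4-bis(methoxymethoxy)-6-{2-[4-(triisopropylsilyloxy)phenyl]ethyl}benzoic acid | O=C(O)c1c(OCOC)cc(OCOC)cc1CCc1ccc(O[Si](C(C)C)(C(C)C)C(C)C)cc1 | intermediate
11 | methyl 2,4-bis(methoxymethoxy)-6-{2-[4-(triisopropylsilyloxy)phenyl]ethyl}benzoate | COC(=O)c1c(OCOC)cc(OCOC)cc1CCc1ccc(O[Si](C(C)C)(C(C)C)C(C)C)cc1 | intermediate
12 | methyl 2,4-dihydroxy-6-{2-[4-(triisopropylsilyloxy)phenyl]ethyl}benzoate | COC(=O)c1c(O)cc(O)cc1CCc1ccc(O[Si](C(C)C)(C(C)C)C(C)C)cc1 | intermediate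
13 | prenyl bromide (1-bromo-3-methylbut-2-ene) | CC(C)=CCBr | starting material
14 | methyl 2,4-dihydroxy-3-(3-methylbut-2-en-1-yl)-6-{2-[4-(triisopropylsilyloxy)phenyl]ethyl}benzoate | COC(=O)c1c(O)c(CC=C(C)C)c(O)cc1CCc1ccc(O[Si](C(C)C)(C(C)C)C(C)C)cc1 | intermediate
15 | 3-methylbut-2-enal | CC(C)=CC=O | starting material
16 | ortho-quinone methide: methyl 2-hydroxy-3-(3-methylbut-2-en-1-yl)-5-(3-methylbut-2-en-1-ylidene)-4-oxo-6-{2-[4-(triisopropylsilyloxy)phenyl]ethyl}cyclohexa-1(6),2-diene-1-carboxylate | COC(=O)C1=C(CCc2ccc(O[Si](C(C)C)(C(C)C)C(C)C)cc2)C(=CC=C(C)C)C(=O)C(CC=C(C)C)=C1O | intermediate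
17 | methyl 7-hydroxy-2,2-dimethyl-8-(3-methylbut-2-en-1-yl)-5-{2-[4-(triisopropylsilyloxy)phenyl]ethyl}-2H-chromene-6-carboxylate | COC(=O)c1c(O)c(CC=C(C)C)c2c(c1CCc1ccc(O[Si](C(C)C)(C(C)C)C(C)C)cc1)C=CC(C)(C)O2 | intermediate
18 | methyl 7-hydroxy-5-[2-(4-hydroxyphenyl)ethyl]-2,2-dimethyl-8-(3-methylbut-2-en-1-yl)-2H-chromene-6-carboxylate (CNP0133674.0) | COC(=O)c1c(O)c(CC=C(C)C)c2c(c1CCc1ccc(O)cc1)C=CC(C)(C)O2 | target

**Step count and risks**

Total step count: 9. Longest linear sequence: 8 steps (3 to 18 through 4, 5, 10, 11, 12, 14 and 17).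

Steps most likely to fail:

1. Step 4. Deprotonation at the carbon between the two acetal oxygens may compete with deprotonation next to fluorine; that aryllithium cannot expel fluoride and would only be carboxylated. Self-addition of 7 to 8 may also occur if the Grignard reagent is not in excess. The fallback sets out from 2 and comes back to the route at 10. Compound 2 would be brominated with NBS in MeCN at 0 °C, which should place bromine para to one acetal oxygen and ortho to fluorine and give 2-bromo-1-fluoro-3,5-bis(methoxymethoxy)benzene F1. Bromine–lithium exchange of F1 with n-BuLi in THF at −78 °C would then deliver 7 at a position fixed by the halogen, not by relative acidities. Addition of 5, warming and carboxylation as in step 4 would lead through 8 and 9 to 10.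

2. Step 7. O-alkylation, alkylation at C5 and double alkylation may compete with C-alkylation at C3. The fallback sets out from 12 and comes back at 14. The non-chelated 4-hydroxyl of 12 would be O-alkylated with isobutyl 2-methylbut-3-en-2-yl carbonate and catalytic Pd(PPh3)4 in THF at 0 °C, which should give the tertiary allyl ether methyl 2-hydroxy-4-(2-methylbut-3-en-2-yloxy)-6-{2-[4-(triisopropylsilyloxy)phenyl]ethyl}benzoate F2. Heating F2 in toluene at about 110 °C should bring about an aromatic Claisen rearrangement. This intramolecular shift delivers the prenyl group only to a carbon ortho to that oxygen, and it should prefer C3 because the chelated 2-hydroxy ester localises double-bond character in the C3–C4 bond and C5 is crowded by the arylethyl chain. The product is 14.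

3. Step 8. Condensation at the crowded C5 of a ring bearing an ester may be slow, so that self-condensation of the enal takes over. The fallback sets out from 14 and comes back at 17. The 4-hydroxyl of 14 would be alkylated with 3-chloro-3-methylbut-1-yne (DBU, catalytic CuCl2, MeCN, 0 °C) to give methyl 2-hydroxy-3-(3-methylbut-2-en-1-yl)-4-(2-methylbut-3-yn-2-yloxy)-6-{2-[4-(triisopropylsilyloxy)phenyl]ethyl}benzoate F3. Heating F3 in N,N-diethylaniline at about 150 °C should trigger a propargyl Claisen rearrangement to the free ortho carbon C5, a 1,5-hydrogen shift to 16 and oxa-6π electrocyclisation to 17.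

Further compounds
F1 | step 4 | 2-bromo-1-fluoro-3,5-bis(methoxymethoxy)benzene | COCOc1cc(F)c(Br)c(OCOC)c1
F2 | step 7 | methyl 2-hydroxy-4-(2-methylbut-3-en-2-yloxy)-6-{2-[4-(triisopropylsilyloxy)phenyl]ethyl}benzoate | COC(=O)c1c(O)cc(OC(C)(C)C=C)cc1CCc1ccc(O[Si](C(C)C)(C(C)C)C(C)C)cc1
F3 | step 8 | methyl 2-hydroxy-3-(3-methylbut-2-en-1-yl)-4-(2-methylbut-3-yn-2-yloxy)-6-{2-[4-(triisopropylsilyloxy)phenyl]ethyl}benzoate | COC(=O)c1c(O)c(CC=C(C)C)c(OC(C)(C)C#C)cc1CCc1ccc(O[Si](C(C)C)(C(C)C)C(C)C)cc1
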